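**Retrosynthetic overview**

1. Target ⇐ tris-TIPS ether ⇐ aryl cuprate opening of a C4 spiro-epoxide. This makes the ArCH2–C4 bond and the tertiary carbinol, and replaces the usual lactone-aldol or benzyl-metal-to-ketone route.
2. Spiro-epoxide ⇐ face-selective epoxidation of a 2-aryl-3-(silyloxymethyl)-4-methylene-THF (C4 set by substrate control).
3. 4-Methylene-THF ⇐ Ti(III) epoxide opening / 5-exo-dig radical cyclisation of an epoxy propargyl ether. This is the key step: it forms the only ring (C3–C4 bond) and sets C3 trans to C2.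
4. Epoxy propargyl ether ⇐ Sharpless kinetic-resolution epoxidation of a racemic aryl vinyl carbinol (sets C2 and installs the radical precursor in one step) ⇐ vanillin + vinylMgBr.
5. Order of events: C2 (reagent control) → THF ring and C3 → C4 → second aryl ring → global desilylation.

Assumption: ring numbering is O1, C2 (aryl), C3 (CH2OH), C4 (C(OH)CH2Ar), C5, so the target is (2R,3S,4R) [IUPAC oxolan-3-ol numbering: 3R,4S,5R], with aryl/CH2OH trans and CH2OH/OH trans; ≥95% ee from Step 3, upgraded by recrystallisation of the final product, is taken as "single enantiomer".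

Ar = 3-methoxy-4-[(triisopropylsilyl)oxy]phenyl throughout.

**Step 1**
Reactants: 1 vanillin; 2 chlorotriisopropylsilane (TIPSCl)
Product: 3, 3-methoxy-4-[(triisopropylsilyl)oxy]benzaldehyde
Conditions: TIPSCl, imidazole, DMF, rt
Reagents that add atoms: TIPSCl, CC(C)[Si](Cl)(C(C)C)C(C)C
Why: Phenol O-silylation; TIPS is chosen because it survives Grignard reagents, NaH, Ti(III), peracid and cuprates, and all silyl groups are removed together at the end.

**Step 2**
Reactants: 3; 4 vinylmagnesium bromide
Product: 5, rac-1-Ar-prop-2-en-1-ol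
Conditions: CH2=CHMgBr, THF, −78 → 0 °C; aq NH4Cl
Reagents that add atoms: vinylmagnesium bromide, C=C[Mg]Br
Why: Grignard 1,2-addition to the aldehyde; the racemate is intended because the next step resolves it.

**Step 3**
Reactants: 5; 6 tert-butyl hydroperoxide
Product: 7, (S)-Ar[(2R)-oxiran-2-yl]methanol (erythro epoxy alcohol; ≤45% yield, expected ≥95% ee)
Conditions: Ti(OiPr)4 (1 equiv), L-(+)-DIPT (1.2 equiv), t-BuOOH (0.45 equiv), 4 Å MS, CH2Cl2, −20 °C, stop at ~45% conversion
Reagents that add atoms: tert-butyl hydroperoxide, CC(C)(C)OO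
Why: Sharpless kinetic resolution (Ti–tartrate epoxidation of a secondary allylic alcohol): with L-(+)-DIPT the (R)-carbinol (aryl outranks vinyl) is the fast-reacting enantiomer and gives the erythro epoxy alcohol, which fixes the future C2 (the label becomes S only because oxiranyl now outranks aryl); unreacted (S)-5 is removed by chromatography, and the oxirane stereocentre does not matter because Step 5 destroys it.

**Step 4**
Reactants: 7; 8 propargyl bromide
Product: 9, (2R)-2-[(S)-Ar(prop-2-yn-1-yloxy)methyl]oxirane
Conditions: NaH, propargyl bromide, n-Bu4NI (cat.), THF, 0 °C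
Reagents that add atoms: propargyl bromide, C#CCBr
Why: Williamson etherification of the alkoxide, with no bond to a stereocentre broken; the reactive electrophile at 0 °C in aprotic solvent outruns Payne rearrangement, as in routine O-benzylations of related 1-substituted 2,3-epoxy alcohols.

**Step 5**
Reactants: 9
Product: 10, [(2R,3S)-2-Ar-4-methylideneoxolan-3-yl]methanol
Conditions: Cp2TiCl2 (2.5 equiv), Zn dust, THF, rt (preformed Cp2TiCl added slowly to 9); aq NaH2PO4
Reagents that add atoms: none (H from THF and work-up)
Why: Nugent–RajanBabu Ti(III) reductive epoxide opening gives the secondary β-titanoxy radical at C3, which closes 5-exo-dig onto the alkyne (forming the ring) and the vinyl radical abstracts H from THF; C3 is set trans to the C2 aryl because the aryl sits pseudo-equatorial and CH2OTi avoids it in the chair-like (Beckwith) transition state, and both oxirane epimers converge through the planar radical (this cyclisation type is established for aryl epoxy propargyl ethers in furano-lignan work, with the minor cis isomer removed by chromatography).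

**Step 6**
Reactants: 10; 2 TIPSCl
Product: 11, triisopropyl{[(2R,3S)-2-Ar-4-methylideneoxolan-3-yl]methoxy}silane
Conditions: TIPSCl, imidazole, DMAP (cat.), DMF, rt → 40 °C
Reagents that add atoms: TIPSCl, CC(C)[Si](Cl)(C(C)C)C(C)C
Why: Silylation of the primary alcohol removes any OH-directed (syn) oxidant delivery and adds bulk on the C3 face for the next step.

**Step 7**
Reactants: 11; 12 mCPBA
Product: 13, (3S,6R,7S)-6-Ar-7-{[(triisopropylsilyl)oxy]methyl}-1,5-dioxaspiro[2.4]heptane (epoxide O trans to C3–CH2OTIPS, cis to the C2 aryl)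
Conditions: mCPBA, NaHCO3, CH2Cl2, 0 °C
Reagents that add atoms: mCPBA, OOC(=O)c1cccc(Cl)c1
Why: Prilezhaev epoxidation under substrate control: the peracid attacks the exocyclic alkene on the face anti to the adjacent C3–CH2OTIPS group, which places the oxygen trans to CH2OTIPS and so sets the C4 configuration of the target; NaHCO3 protects the benzylic ether from acid.

**Step 8**
Reactants: 14 4-bromo-2-methoxyphenol; 2 TIPSCl
Product: 15, (4-bromo-2-methoxyphenoxy)triisopropylsilane
Conditions: TIPSCl, imidazole, DMF, rt
Reagents that add atoms: TIPSCl, CC(C)[Si](Cl)(C(C)C)C(C)C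
Why: Phenol silylation gives an aryl bromide that forms a Grignard reagent cleanly.

**Step 9**
Reactants: 13; 15 (as its Grignard reagent)
Product: 16, (3R,4S,5R)-5-Ar-3-(Ar-methyl)-4-{[(triisopropylsilyl)oxy]methyl}oxolan-3-ol
Conditions: 15, Mg, THF → ArMgBr (3 equiv); CuI (20 mol %), then 13, THF, −30 → 0 °C; aq NH4Cl
Reagents that add atoms: 3-methoxy-4-(triisopropylsilyloxy)phenylmagnesium bromide (from 15), COc1cc([Mg]Br)ccc1O[Si](C(C)C)(C(C)C)C(C)C
Why: Copper-catalysed SN2 opening of a 2,2-disubstituted epoxide by an aryl Grignard at the CH2 terminus forms the ArCH2–C4 bond and frees the tertiary alcohol; the C4–O bond is untouched, so the configuration from Step 7 is retained.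

**Step 10**
Reactants: 16
Product: 17, (3R,4S,5R)-5-(4-hydroxy-3-methoxyphenyl)-3-[(4-hydroxy-3-methoxyphenyl)methyl]-4-(hydroxymethyl)oxolan-3-ol (target)
Conditions: TBAF (4 equiv), AcOH (4 equiv), THF, 0 °C → rt
Reagents that add atoms: none
Why: Fluoride cleaves the two aryl and one alkyl silyl ethers in one operation; AcOH buffering prevents phenoxide-triggered quinone-methide ring opening of the p-hydroxybenzylic ether, and no stereocentre is touched.

**Compound list**

1 | vanillin | COc1cc(C=O)ccc1O | starting material
2 | chlorotriisopropylsilane | CC(C)[Si](Cl)(C(C)C)C(C)C | starting material (reagent)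
3 | 3-methoxy-4-[(triisopropylsilyl)oxy]benzaldehyde | COc1cc(C=O)ccc1O[Si](C(C)C)(C(C)C)C(C)C | intermediate
4 | vinylmagnesium bromide | C=C[Mg]Br | starting material (reagent)
5 | rac-1-Ar-prop-2-en-1-ol | COc1cc(C(O)C=C)ccc1O[Si](C(C)C)(C(C)C)C(C)C | intermediate
6 | tert-butyl hydroperoxide | CC(C)(C)OO | starting material (reagent)
7 | (S)-Ar[(2R)-oxiran-2-yl]methanol | O[C@@H](c1ccc(O[Si](C(C)C)(C(C)C)C(C)C)c(OC)c1)[C@H]2CO2 | intermediate
8 | propargyl bromide | C#CCBr | starting material (reagent)
9 | (2R)-2-[(S)-Ar(prop-2-yn-1-yloxy)methyl]oxirane | C#CCO[C@@H](c1ccc(O[Si](C(C)C)(C(C)C)C(C)C)c(OC)c1)[C@H]2CO2 | intermediate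
10 | [(2R,3S)-2-Ar-4-methylideneoxolan-3-yl]methanol | C=C1CO[C@@H](c2ccc(O[Si](C(C)C)(C(C)C)C(C)C)c(OC)c2)[C@@H]1CO | intermediate
11 | TIPS ether of 10 | C=C1CO[C@@H](c2ccc(O[Si](C(C)C)(C(C)C)C(C)C)c(OC)c2)[C@@H]1CO[Si](C(C)C)(C(C)C)C(C)C | intermediate
12 | mCPBA | OOC(=O)c1cccc(Cl)c1 | starting material (reagent)
13 | (3S,6R,7S)-6-Ar-7-(TIPSO-methyl)-1,5-dioxaspiro[2.4]heptane | C1[C@]2(O1)CO[C@@H](c3ccc(O[Si](C(C)C)(C(C)C)C(C)C)c(OC)c3)[C@@H]2CO[Si](C(C)C)(C(C)C)C(C)C | intermediate
14 | 4-bromo-2-methoxyphenol | COc1cc(Br)ccc1O | starting material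
15 | (4-bromo-2-methoxyphenoxy)triisopropylsilane | COc1cc(Br)ccc1O[Si](C(C)C)(C(C)C)C(C)C | intermediate
16 | (3R,4S,5R)-5-Ar-3-(Ar-methyl)-4-(TIPSO-methyl)oxolan-3-ol | COc1cc(C[C@]2(O)CO[C@@H](c3ccc(O[Si](C(C)C)(C(C)C)C(C)C)c(OC)c3)[C@@H]2CO[Si](C(C)C)(C(C)C)C(C)C)ccc1O[Si](C(C)C)(C(C)C)C(C)C | intermediate
17 | CID44566587 | COc1cc(C[C@]2(O)CO[C@@H](c3ccc(O)c(OC)c3)[C@@H]2CO)ccc1O | target

**Step count**

Total steps: 10. Longest linear sequence: 9 (Steps 1–7, 9, 10).

**Three steps most likely to fail, with fallbacks**

- **Step 7 (facial selectivity at C4).** Selectivity rests only on the C3 substituent and may be modest. Fallback: put the second aryl on the alkyne instead (alkylate 7 with the 3-aryl-propargyl bromide), so Step 5 gives the 4-benzylidene-THF. Then use reagent-controlled Shi epoxidation and hydride opening at the benzylic carbon (LiEt3BH) to reach 16, with no cuprate step.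
- **Step 5 (radical cyclisation).** Risks are the cis/trans ratio at C3 and premature reduction of the radical followed by β-alkoxide elimination. Fallback: recover (R)-5 from a resolution with D-(−)-DIPT, O-propargylate it, and close the ring by Pd-catalysed borylative 1,6-enyne cyclisation (B2pin2) followed by C–B oxidation to 10.
- **Step 3 (kinetic resolution).** It is capped at about 45% yield, the electron-rich benzylic carbinol is Lewis-acid sensitive, and the ee depends on stopping at the right conversion. Fallback: set C2 catalytically by Ir–phosphoramidite asymmetric allylic etherification of the (E)-cinnamyl methyl carbonate with propargyl alcohol to give the (R)-branched propargyl ether, then epoxidise with buffered mCPBA; either epoxide epimer converges in Step 5.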